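**Strategy.** The flavanone is cut at the O1–C2 bond of the pyranone (C) ring: the β-aryloxy ketone O1–C2–C3–C4=O is a latent oxa-Michael adduct. All five benzene rings and the four diarylmethane links are first assembled on an acetophenone in which only the phenol next to the C8 benzyl carbon is free. A removable tert-butyl ester at C3 turns the chalcone into an alkylidene β-ketoester; a cinchona thiourea then closes the C ring enantioselectively and acid removes the ester in the same flask. One operation thus delivers the last ring, the C2 stereocentre and, because O5 is blocked, the C6/C8 placement of the two benzyl groups.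

Key step: step 10

Assumption: 4-(benzyloxy)-3-bromobenzaldehyde, 2-(benzyloxy)benzyl bromide and 2′,4′-bis(benzyloxy)-6′-hydroxyacetophenone are taken as catalogue compounds, and the quinidine-derived thiourea is taken to give the 2S series (its quinine-derived pseudoenantiomer is used if the sense proves opposite).

Ring labels used below: A ring is the phloroglucinol core, C ring the pyranone; P1 is the phenol ring on the C8 methylene; P2, P3 and P4 are the phenol rings of the chain on C6 (P2 attached to the C6 methylene, P4 terminal). Primed locants refer to the acetophenone ring.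

Step 1
Reactants: 1 2,6-dibromophenol
Product: 2 2-(benzyloxy)-1,3-dibromobenzene
Conditions: BnBr, K2CO3, DMF, 50 °C
Reagents that add atoms: benzyl bromide, BrCc1ccccc1
Why: Williamson ether synthesis (SN2 of the phenoxide on benzyl bromide) should protect the future P3 phenol as a benzyl ether that tolerates organolithiums and acid and is removed with all the others in the last step.

Step 2
Reactants: 2 2-(benzyloxy)-1,3-dibromobenzene; 3 2-(benzyloxy)benzaldehyde; 4 4-(benzyloxy)-3-bromobenzaldehyde
Product: 8 [2-(benzyloxy)-3-{[4-(benzyloxy)-3-bromophenyl](hydroxy)methyl}phenyl][2-(benzyloxy)phenyl]methanol (diastereomer mixture), via monolithiated arene 5 (not isolated), via bromo lithium alkoxide 6 (not isolated), via lithiated lithium alkoxide 7 (not isolated)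
Conditions: n-BuLi (1.0 equiv), THF, −78 °C; 3; n-BuLi (1.05 equiv), −78 °C; 4; −78 → −20 °C; H2O quench
Reagents that add atoms: none
Why: Sequential bromine–lithium exchange and 1,2-addition to aldehydes should work because the first exchange on the symmetrical dibromide is mono-selective at −78 °C, the lithium alkoxide formed with 3 does not disturb the second exchange at the remaining C–Br bond, and the bromo-aldehyde 4 is added last so that its own bromide never meets butyllithium; the two carbinol centres form without control and are erased in step 3.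

Step 3
Reactants: 8 bis-carbinol
Product: 9 1-(benzyloxy)-4-{2-(benzyloxy)-3-[2-(benzyloxy)benzyl]benzyl}-2-bromobenzene
Conditions: Et3SiH (5 equiv), TFA, CH2Cl2, 0 °C
Reagents that add atoms: none
Why: Ionic hydrogenation (silane/Brønsted acid) should reduce both doubly benzylic carbinols through alkoxy-stabilised diarylmethyl cations while the aryl bromide and the benzyl ethers are inert at 0 °C.

Step 4
Reactants: 9 trimer aryl bromide
Product: 11 {2-(benzyloxy)-5-{2-(benzyloxy)-3-[2-(benzyloxy)benzyl]benzyl}phenyl}methanol, via trimer aryllithium 10 (not isolated)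
Conditions: n-BuLi, THF, −78 °C; dry paraformaldehyde, −78 °C → rt; H2O quench
Reagents that add atoms: formaldehyde (from paraformaldehyde), C=O
Why: Bromine–lithium exchange is faster than deprotonation of the diarylmethane CH2 groups at −78 °C, and 1,2-addition of the aryllithium to formaldehyde gives the benzylic alcohol that serves as cation precursor in step 7.

Step 5
Reactants: 12 1-[2,4-bis(benzyloxy)-6-hydroxyphenyl]ethan-1-one
Product: 13 1-[4,6-bis(benzyloxy)-2-hydroxy-3-iodophenyl]ethan-1-one
Conditions: BnMe3N·ICl2 (1.05 equiv), NaHCO3, CH2Cl2/MeOH, rt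
Reagents that add atoms: benzyltrimethylammonium dichloroiodate, C[N+](C)(C)Cc1ccccc1.Cl[I-]Cl
Why: Electrophilic aromatic iodination in which the free, carbonyl-chelated 2′-OH should direct the bulky reagent to its ortho carbon C3′, which is also less hindered than C5′ between two benzyloxy groups, so that the later C8 substituent is placed next to the only free phenol.

Step 6
Reactants: 13 3′-iodo ketone; 14 2-(benzyloxy)benzyl bromide
Product: 16 1-{4,6-bis(benzyloxy)-3-[2-(benzyloxy)benzyl]-2-hydroxyphenyl}ethan-1-one, via benzylic zinc bromide 15 (not isolated)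
Conditions: 14, Zn dust, LiCl, THF, rt; then 13, Pd(OAc)2 (2 mol%), SPhos (4 mol%), THF, rt → 50 °C (zinc reagent 2.2 equiv, slow addition)
Reagents that add atoms: none
Why: Negishi sp2–sp3 cross-coupling of a benzylic zinc reagent with the hindered aryl iodide under Pd/SPhos, a catalyst system that tolerates the ketone and the chelated phenolic OH when the zinc reagent is in excess.

Step 7
Reactants: 16 3′-(2-benzyloxybenzyl) ketone; 11 trimer benzylic alcohol
Product: 17 1-[4,6-bis(benzyloxy)-2-hydroxy-3-(2-benzyloxybenzyl)-5-{2-benzyloxy-5-[2-benzyloxy-3-(2-benzyloxybenzyl)benzyl]benzyl}phenyl]ethan-1-one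
Conditions: Bi(OTf)3 (5 mol%), CH2Cl2/MeNO2, 0 °C → rt, 16 in slight excess
Reagents that add atoms: none
Why: Friedel–Crafts benzylation in which Lewis-acid ionisation of the ortho-benzyloxybenzyl alcohol gives a stabilised benzylic cation that should be captured by C5′, the only unsubstituted A-ring carbon and, being para to the free OH and ortho to two benzyloxy groups, the most nucleophilic arene position present.

Step 8
Reactants: 17 fully substituted acetophenone
Product: 19 tert-butyl 3-oxo-3-aryl-propanoate of 17 (aryl as in 17), via dilithium phenoxide-enolate 18 (not isolated)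
Conditions: LiHMDS (3.3 equiv), THF, −78 °C; Boc2O (1.1 equiv), −78 → 0 °C; AcOH quench
Reagents that add atoms: di-tert-butyl dicarbonate, CC(C)(C)OC(=O)OC(=O)OC(C)(C)C
Why: Claisen-type C-acylation of the ketone enolate by Boc2O (any aryl tert-butyl carbonate formed at oxygen passes its acyl group to carbon in a Baker–Venkataraman-type shift, phenoxide being the better leaving group) should install the C3 ester that activates the enone for step 10 and is removed there.

Step 9
Reactants: 19 β-ketoester; 20 benzaldehyde
Product: 21 tert-butyl 2-aroyl-3-phenylprop-2-enoate (aryl as in 17; alkene geometry not defined)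
Conditions: piperidine (20 mol%), AcOH (20 mol%), 4 Å MS, toluene, rt; rapid chromatography
Reagents that add atoms: none
Why: Knoevenagel condensation of the 1,3-dicarbonyl compound with benzaldehyde under piperidinium acetate with water removal gives the doubly activated benzylidene, whose geometry leaves no stereo-element in the final product because C3 becomes CH2.

Step 10
Reactants: 21 alkylidene β-ketoester
Product: 23 (2S)-5,7-bis(benzyloxy)-8-(2-benzyloxybenzyl)-6-{2-benzyloxy-5-[2-benzyloxy-3-(2-benzyloxybenzyl)benzyl]benzyl}-2-phenylchroman-4-one, via tert-butyl chromanone-3-carboxylate 22 (not isolated)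
Conditions: quinidine-derived 9-epi-amino 3,5-bis(trifluoromethyl)phenyl thiourea (10 mol%), toluene, −25 °C; then TsOH·H2O (0.5 equiv), 80 °C
Reagents that add atoms: none
Why: The quinuclidine nitrogen of the bifunctional catalyst activates the only free phenol (O1–H) while the thiourea binds the 1,3-dicarbonyl unit of the doubly activated enone, so O1 adds to the benzylidene carbon (future C2) in an intramolecular oxa-Michael addition, and acid then removes the tert-butyl ester as 2-methylpropene and CO2. The closest known reaction type is the cinchona-thiourea-catalysed oxa-conjugate addition of 2-hydroxyaryl alkylidene β-ketoesters with decarboxylation in the same flask, an established enantioselective flavanone synthesis. The pyranone ring closes in the 6-endo-trig mode. C2 is set by the catalyst alone (face selection on the enone, no stereocentre in the substrate), and the C3 centre formed in 22 is erased on decarboxylation. The step needs regioselection between the two oxygens ortho to the acyl group and enantioselection: the first is secured because O5, O7 and all side-chain phenols are benzyl ethers, so only the oxygen next to the carbon bearing the 2-benzyloxybenzyl group can cyclise, which fixes that group at C8 and the chain at C6; the second is protected by decarboxylating under acid, with no base present after ring closure that could reopen the ring.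

Step 11
Reactants: 23 hexa-O-benzyl flavanone
Product: 24 (2S)-5,7-dihydroxy-8-(2-hydroxybenzyl)-6-{2-hydroxy-5-[2-hydroxy-3-(2-hydroxybenzyl)benzyl]benzyl}-2-phenylchroman-4-one (CNP0107650.1)
Conditions: H2 (1 atm), Pd(OH)2/C, EtOAc/MeOH, rt
Reagents that add atoms: none
Why: Catalytic hydrogenolysis of the six benzyl aryl ethers under neutral conditions should free all phenols without touching the diarylmethane C–C bonds, the chelated C4 ketone or the configuration at C2, since neither base nor strong acid is present to open the C ring.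

**Compound list**

1 | 2,6-dibromophenol | Oc1c(Br)cccc1Br | starting material
2 | 2-(benzyloxy)-1,3-dibromobenzene | Brc1cccc(Br)c1OCc1ccccc1 | intermediate
3 | 2-(benzyloxy)benzaldehyde | O=Cc1ccccc1OCc1ccccc1 | starting material
4 | 4-(benzyloxy)-3-bromobenzaldehyde | O=Cc1ccc(OCc2ccccc2)c(Br)c1 | starting material
5 | [2-(benzyloxy)-3-bromophenyl]lithium | [Li]c1cccc(Br)c1OCc1ccccc1 | intermediate (not isolated)
6 | lithium [2-(benzyloxy)-3-bromophenyl][2-(benzyloxy)phenyl]methanolate | [Li]OC(c1ccccc1OCc1ccccc1)c1cccc(Br)c1OCc1ccccc1 | intermediate (not isolated)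
7 | lithium [2-(benzyloxy)-3-lithiophenyl][2-(benzyloxy)phenyl]methanolate | [Li]OC(c1ccccc1OCc1ccccc1)c1cccc([Li])c1OCc1ccccc1 | intermediate (not isolated)
8 | [2-(benzyloxy)-3-{[4-(benzyloxy)-3-bromophenyl](hydroxy)methyl}phenyl][2-(benzyloxy)phenyl]methanol (diastereomer mixture) | OC(c1ccccc1OCc1ccccc1)c1cccc(C(O)c2ccc(OCc3ccccc3)c(Br)c2)c1OCc1ccccc1 | intermediate
9 | 1-(benzyloxy)-4-{2-(benzyloxy)-3-[2-(benzyloxy)benzyl]benzyl}-2-bromobenzene | Brc1cc(Cc2cccc(Cc3ccccc3OCc3ccccc3)c2OCc2ccccc2)ccc1OCc1ccccc1 | intermediate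
10 | aryllithium from 9 (Li in place of Br) | [Li]c1cc(Cc2cccc(Cc3ccccc3OCc3ccccc3)c2OCc2ccccc2)ccc1OCc1ccccc1 | intermediate (not isolated)
11 | {2-(benzyloxy)-5-{2-(benzyloxy)-3-[2-(benzyloxy)benzyl]benzyl}phenyl}methanol | OCc1cc(Cc2cccc(Cc3ccccc3OCc3ccccc3)c2OCc2ccccc2)ccc1OCc1ccccc1 | intermediate
12 | 1-[2,4-bis(benzyloxy)-6-hydroxyphenyl]ethan-1-one | CC(=O)c1c(O)cc(OCc2ccccc2)cc1OCc1ccccc1 | starting material
13 | 1-[4,6-bis(benzyloxy)-2-hydroxy-3-iodophenyl]ethan-1-one | CC(=O)c1c(O)c(I)c(OCc2ccccc2)cc1OCc1ccccc1 | intermediate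
14 | 2-(benzyloxy)benzyl bromide | BrCc1ccccc1OCc1ccccc1 | starting material
15 | [2-(benzyloxy)benzyl]zinc bromide | Br[Zn]Cc1ccccc1OCc1ccccc1 | intermediate (not isolated)
16 | 1-{4,6-bis(benzyloxy)-3-[2-(benzyloxy)benzyl]-2-hydroxyphenyl}ethan-1-one | CC(=O)c1c(O)c(Cc2ccccc2OCc2ccccc2)c(OCc2ccccc2)cc1OCc1ccccc1 | intermediate
17 | 1-[4,6-bis(benzyloxy)-2-hydroxy-3-(2-benzyloxybenzyl)-5-{2-benzyloxy-5-[2-benzyloxy-3-(2-benzyloxybenzyl)benzyl]benzyl}phenyl]ethan-1-one | CC(=O)c1c(O)c(Cc2ccccc2OCc2ccccc2)c(OCc2ccccc2)c(Cc2cc(Cc3cccc(Cc4ccccc4OCc4ccccc4)c3OCc3ccccc3)ccc2OCc2ccccc2)c1OCc1ccccc1 | intermediate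
18 | dilithium phenoxide-enolate of 17 | [Li]OC(=C)c1c(O[Li])c(Cc2ccccc2OCc2ccccc2)c(OCc2ccccc2)c(Cc2cc(Cc3cccc(Cc4ccccc4OCc4ccccc4)c3OCc3ccccc3)ccc2OCc2ccccc2)c1OCc1ccccc1 | intermediate (not isolated)
19 | tert-butyl 3-oxo-3-aryl-propanoate (aryl as in 17) | CC(C)(C)OC(=O)CC(=O)c1c(O)c(Cc2ccccc2OCc2ccccc2)c(OCc2ccccc2)c(Cc2cc(Cc3cccc(Cc4ccccc4OCc4ccccc4)c3OCc3ccccc3)ccc2OCc2ccccc2)c1OCc1ccccc1 | intermediate
20 | benzaldehyde | O=Cc1ccccc1 | starting material
21 | tert-butyl 2-aroyl-3-phenylprop-2-enoate (aryl as in 17; alkene geometry not defined) | CC(C)(C)OC(=O)C(=Cc1ccccc1)C(=O)c1c(O)c(Cc2ccccc2OCc2ccccc2)c(OCc2ccccc2)c(Cc2cc(Cc3cccc(Cc4ccccc4OCc4ccccc4)c3OCc3ccccc3)ccc2OCc2ccccc2)c1OCc1ccccc1 | intermediate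
22 | tert-butyl (2S)-4-oxo-2-phenylchromane-3-carboxylate carrying the substituents of 23 (C3 configuration not defined) | O=C1C(C(=O)OC(C)(C)C)[C@@H](c2ccccc2)Oc2c(Cc3ccccc3OCc3ccccc3)c(OCc3ccccc3)c(Cc3cc(Cc4cccc(Cc5ccccc5OCc5ccccc5)c4OCc4ccccc4)ccc3OCc3ccccc3)c(OCc3ccccc3)c21 | intermediate (not isolated)
23 | (2S)-5,7-bis(benzyloxy)-8-(2-benzyloxybenzyl)-6-{2-benzyloxy-5-[2-benzyloxy-3-(2-benzyloxybenzyl)benzyl]benzyl}-2-phenylchroman-4-one | O=C1C[C@@H](c2ccccc2)Oc2c(Cc3ccccc3OCc3ccccc3)c(OCc3ccccc3)c(Cc3cc(Cc4cccc(Cc5ccccc5OCc5ccccc5)c4OCc4ccccc4)ccc3OCc3ccccc3)c(OCc3ccccc3)c21 | intermediate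
24 | (2S)-5,7-dihydroxy-8-(2-hydroxybenzyl)-6-{2-hydroxy-5-[2-hydroxy-3-(2-hydroxybenzyl)benzyl]benzyl}-2-phenylchroman-4-one | O=C1C[C@@H](c2ccccc2)Oc2c(Cc3ccccc3O)c(O)c(Cc3cc(Cc4cccc(Cc5ccccc5O)c4O)ccc3O)c(O)c21 | target

**Step count.** Total: 11 steps. Longest linear sequence: 9 steps (1 → 2 → 8 → 9 → 11 → 17 → 19 → 21 → 23 → 24, i.e. steps 1–4 and 7–11).

**Steps most likely to fail**

1. Step 10. Facial selection at C2 may be insufficient on this di-ortho-substituted aroyl alkylidene. Uncatalysed cyclisation of 21 may compete. Reversible ring opening during the acidic decarboxylation may erode the enantiomeric purity. Fallback, setting out from 17 and returning at 23 (steps 8–10 bypassed): 17 is silylated with TMSOTf/Et3N (CH2Cl2, 0 °C) to the aryl silyl ether/silyl enol ether F1. A SiCl4-mediated, chiral-bisphosphoramide-catalysed enantioselective Mukaiyama aldol addition to benzaldehyde 20 (CH2Cl2, −78 °C; aqueous KF/NaHCO3 work-up, which also frees the phenol) gives the (R)-β-hydroxy ketone F2. Mitsunobu cyclisation (PPh3, DIAD, THF, 0 °C) then closes the C ring by SN2 displacement with inversion at the carbinol carbon and gives 23 with 2S configuration.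

2. Step 7. The benzylic cation may be captured by the alkoxy-arene rings of a second molecule (oligomerisation) instead of the hindered C5′, and the acid may scramble benzyl ethers. Fallback, setting out from 16 and 11 and returning at 17: NBS (MeCN, 0 °C) brominates the only open A-ring carbon of 16 to give the 5′-bromo ketone F3. Alcohol 11 is converted with SOCl2 (CH2Cl2, 0 °C) into the benzylic chloride F4 and then with zinc dust/LiCl (THF) into the benzylic zinc chloride F5. Negishi coupling of F3 with F5 (Pd(OAc)2/SPhos, THF, 50 °C) gives 17.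

3. Step 5. The iodination may not discriminate sufficiently between the carbon ortho and the carbon para to the free phenol, or may run on to di-iodination. Fallback, setting out from 12 and 3 and returning at 16 (steps 5 and 6 replaced): 12 is condensed with aldehyde 3 and phenylboronic acid (cat. propionic acid, toluene, reflux with water removal) to the 2-phenyl-4-aryl-4H-1,3,2-benzodioxaborin F6. In this ring the boron tether on the phenol oxygen can deliver the aldehyde carbon only to the ortho carbon C3′. Ionic hydrogenation of the benzylic C–O bond (Et3SiH, TFA, CH2Cl2, 0 °C) and hydrolytic loss of phenylboronic acid give 16 without any site-selective halogenation.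

**Further compounds**

F1 | step 10 | trimethylsilyl enol ether of 17 with the 2′-oxygen as trimethylsilyl ether | C=C(O[Si](C)(C)C)c1c(O[Si](C)(C)C)c(Cc2ccccc2OCc2ccccc2)c(OCc2ccccc2)c(Cc2cc(Cc3cccc(Cc4ccccc4OCc4ccccc4)c3OCc3ccccc3)ccc2OCc2ccccc2)c1OCc1ccccc1
F2 | step 10 | (3R)-3-hydroxy-3-phenyl-1-aryl-propan-1-one (aryl as in 17) | O[C@H](CC(=O)c1c(O)c(Cc2ccccc2OCc2ccccc2)c(OCc2ccccc2)c(Cc2cc(Cc3cccc(Cc4ccccc4OCc4ccccc4)c3OCc3ccccc3)ccc2OCc2ccccc2)c1OCc1ccccc1)c1ccccc1
F3 | step 7 | 1-{4,6-bis(benzyloxy)-3-[2-(benzyloxy)benzyl]-5-bromo-2-hydroxyphenyl}ethan-1-one | CC(=O)c1c(O)c(Cc2ccccc2OCc2ccccc2)c(OCc2ccccc2)c(Br)c1OCc1ccccc1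
F4 | step 7 | 1-(benzyloxy)-4-{2-(benzyloxy)-3-[2-(benzyloxy)benzyl]benzyl}-2-(chloromethyl)benzene | ClCc1cc(Cc2cccc(Cc3ccccc3OCc3ccccc3)c2OCc2ccccc2)ccc1OCc1ccccc1
F5 | step 7 | benzylic zinc chloride from F4 | Cl[Zn]Cc1cc(Cc2cccc(Cc3ccccc3OCc3ccccc3)c2OCc2ccccc2)ccc1OCc1ccccc1
F6 | step 5 | 1-{5,7-bis(benzyloxy)-4-[2-(benzyloxy)phenyl]-2-phenyl-4H-1,3,2-benzodioxaborin-8-yl}ethan-1-one (racemic at C4) | CC(=O)c1c(OCc2ccccc2)cc(OCc2ccccc2)c2c1OB(c1ccccc1)OC2c1ccccc1OCc1ccccc1
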